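**Retrosynthetic overview**
- The C6–CH2 and C8–CH2 bonds are cut last. Both are o-quinone methide Friedel–Crafts benzylations of (2S)-pinocembrin: first at C6 with a pre-built tris-phenol saligenin, then at C8 with salicyl alcohol.
- (2S)-Pinocembrin comes from the achiral, symmetric pinocembrin chalcone by the chalcone-isomerase oxa-Michael closure, which makes the only new ring (pyranone ring C) and the only stereocentre in one step.
- The chalcone comes from phloroacetophenone and benzaldehyde by an unprotected aldol condensation.
- The tris-phenol saligenin comes from 2,2'-methylenediphenol and methyl 5-formylsalicylate by a boron-templated, ortho-specific reductive coupling, then ester reduction.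
- Ring order: rings A and B and the four phenol rings are bought; ring C is the only ring formed (step 2); no protecting groups are used.

Assumption: recombinant Medicago sativa chalcone isomerase (UniProt P28012), obtained by routine expression in E. coli, is used as a catalyst and is not counted as a starting material.

**Route**

Step 1
Reactants: 1 anhydrous phloroacetophenone (2',4',6'-trihydroxyacetophenone); 2 benzaldehyde
Product: 4 (E)-2',4',6'-trihydroxychalcone (pinocembrin chalcone), via aldol adduct 3 (not isolated)
Conditions: LiN(SiMe3)2 (4.4 equiv), THF, −78 °C; 2 (1.1 equiv), −78 °C to rt; cold 1 M HCl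
Reagents that add atoms: none
Why: Claisen–Schmidt (crossed aldol) condensation on fully deprotonated 1 (three lithium phenoxides plus the lithium enolate), which needs no protecting groups; adduct 3 dehydrates by E1cB (completed on the acid quench) to the (E)-enone, the poly-anion cannot close to the flavanone before the quench, and no stereocentre is formed.

Step 2
Reactants: 4 pinocembrin chalcone
Product: 5 (2S)-pinocembrin [(2S)-5,7-dihydroxy-2-phenylchroman-4-one]
Conditions: chalcone isomerase (Medicago sativa, UniProt P28012, ca. 0.05 mol%), K2HPO4/KH2PO4 buffer (50 mM, pH 6.8), DMSO (10% v/v), 25 °C; 4 fed slowly as a DMSO solution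
Reagents that add atoms: none
Why: Chalcone-isomerase reaction, an intramolecular 6-endo-trig oxa-Michael addition: the enzyme lets the ortho-phenoxide add to one face of the enone β-carbon only, which sets C2 as S in >99% ee (the two ortho-OH groups of symmetric 4 are equivalent, so there is no regiochemical question), and its rate, about 10^7 times that of the spontaneous closure, suppresses the racemic background at pH 6.8.

Step 3
Reactants: 6 2,2'-methylenediphenol (2.5 equiv, excess recovered); 7 methyl 5-formylsalicylate
Product: 9 methyl 2-hydroxy-5-[2-hydroxy-3-(2-hydroxybenzyl)benzyl]benzoate, via benzodioxaborin 8 (not isolated)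
Conditions: PhB(OH)2 (2.5 equiv), EtCO2H (cat.), toluene, reflux, Dean–Stark; then Et3SiH (10 equiv), CF3CO2H, CH2Cl2, 0 °C to rt
Reagents that add atoms: phenylboronic acid, OB(O)c1ccccc1 (its boron and phenyl are held in 8 only and none is left in 9)
Why: Nagata-type boron-templated ortho-hydroxyalkylation followed by ionic hydrogenation: boron esterifies a phenol oxygen of 6 and delivers the bound aldehyde of 7 only to the free ortho carbon (excess 6 stops the reaction at one ring), the aldehyde carbon of 7 already sits para to its own OH, and in CF3CO2H the benzylic C–O bond of 8 ionises to a para-hydroxy-stabilised diarylmethyl cation that Et3SiH reduces faster than a phenol ring can attack it; the stereocentre of 8 is erased.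

Step 4
Reactants: 9 methyl 2-hydroxy-5-[2-hydroxy-3-(2-hydroxybenzyl)benzyl]benzoate
Product: 10 2-(hydroxymethyl)-4-[2-hydroxy-3-(2-hydroxybenzyl)benzyl]phenol (tris-phenol saligenin)
Conditions: LiAlH4 (5 equiv), THF, 0 °C to rt
Reagents that add atoms: none
Why: Hydride reduction of a salicylate ester to the saligenin (ester to primary alcohol): the three phenols only consume hydride, the diarylmethane bridges are inert, and at rt the new benzylic alcohol is not reduced further; no stereocentre.

Step 5
Reactants: 5 (2S)-pinocembrin (1.5 equiv, excess recovered); 10 tris-phenol saligenin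
Product: 12 (2S)-5,7-dihydroxy-6-{2-hydroxy-5-[2-hydroxy-3-(2-hydroxybenzyl)benzyl]benzyl}-2-phenylchroman-4-one, via o-quinone methide 11 (not isolated)
Conditions: ZnCl2 (3 equiv), 1,4-dioxane, 50 °C, 10 added over 6 h
Reagents that add atoms: none
Why: Friedel–Crafts-type ortho-hydroxybenzylation through the zinc-bound o-quinone methide 11: the phloroglucinol ring A of 5 is far more nucleophilic than the phenol rings of 10, and C6, the only carbon ortho to both the zinc-chelated 5-O and the free 7-OH, is expected to be attacked in preference to C8 (the 8-isomer and the 6,8-bis adduct are removed by chromatography, regiochemistry confirmed by HMBC from the chelated 5-OH); C2 is not touched under these non-basic conditions.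

Step 6
Reactants: 12 the 6-substituted (2S)-flavanone; 13 salicyl alcohol (2-hydroxybenzyl alcohol, 1.3 equiv)
Product: 15 (2S)-5,7-dihydroxy-6-{2-hydroxy-5-[2-hydroxy-3-(2-hydroxybenzyl)benzyl]benzyl}-8-(2-hydroxybenzyl)-2-phenylchroman-4-one (the target CNP0107650.1), via o-quinone methide 14 (not isolated)
Conditions: ZnCl2 (3 equiv), 1,4-dioxane, 50 °C
Reagents that add atoms: none
Why: The same zinc-mediated o-quinone methide Friedel–Crafts benzylation: C8 is the last free carbon of ring A and is still far more nucleophilic than the four side-chain phenol rings, so a slight excess of 13 gives the target; the (2S) centre set in step 2 is untouched and the ee is checked by chiral HPLC.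

**Compound list**

1 | phloroacetophenone (2',4',6'-trihydroxyacetophenone) | CC(=O)c1c(O)cc(O)cc1O | starting material
2 | benzaldehyde | O=Cc1ccccc1 | starting material
3 | aldol adduct, 3-hydroxy-3-phenyl-1-(2,4,6-trihydroxyphenyl)propan-1-one (racemic, not isolated) | O=C(CC(O)c1ccccc1)c1c(O)cc(O)cc1O | intermediate
4 | (E)-2',4',6'-trihydroxychalcone (pinocembrin chalcone) | O=C(/C=C/c1ccccc1)c1c(O)cc(O)cc1O | intermediate
5 | (2S)-pinocembrin, (2S)-5,7-dihydroxy-2-phenylchroman-4-one | O=C1C[C@@H](c2ccccc2)Oc2cc(O)cc(O)c21 | intermediate
6 | 2,2'-methylenediphenol, bis(2-hydroxyphenyl)methane | Oc1ccccc1Cc1ccccc1O | starting material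
7 | methyl 5-formylsalicylate (methyl 5-formyl-2-hydroxybenzoate) | COC(=O)c1cc(C=O)ccc1O | starting material
8 | benzodioxaborin, methyl 2-hydroxy-5-[8-(2-hydroxybenzyl)-2-phenyl-4H-1,3,2-benzodioxaborin-4-yl]benzoate (racemic, not isolated) | COC(=O)c1cc(C2OB(c3ccccc3)Oc3c(Cc4ccccc4O)cccc32)ccc1O | intermediate
9 | methyl 2-hydroxy-5-[2-hydroxy-3-(2-hydroxybenzyl)benzyl]benzoate | COC(=O)c1cc(Cc2cccc(Cc3ccccc3O)c2O)ccc1O | intermediate
10 | 2-(hydroxymethyl)-4-[2-hydroxy-3-(2-hydroxybenzyl)benzyl]phenol (tris-phenol saligenin) | OCc1cc(Cc2cccc(Cc3ccccc3O)c2O)ccc1O | intermediate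
11 | o-quinone methide of 10, 4-[2-hydroxy-3-(2-hydroxybenzyl)benzyl]-6-methylidenecyclohexa-2,4-dien-1-one (not isolated) | C=C1C=C(Cc2cccc(Cc3ccccc3O)c2O)C=CC1=O | intermediate
12 | (2S)-5,7-dihydroxy-6-{2-hydroxy-5-[2-hydroxy-3-(2-hydroxybenzyl)benzyl]benzyl}-2-phenylchroman-4-one | O=C1C[C@@H](c2ccccc2)Oc2cc(O)c(Cc3cc(Cc4cccc(Cc5ccccc5O)c4O)ccc3O)c(O)c21 | intermediate
13 | salicyl alcohol (2-hydroxybenzyl alcohol) | OCc1ccccc1O | starting material
14 | o-quinone methide of 13, 6-methylidenecyclohexa-2,4-dien-1-one (not isolated) | C=C1C=CC=CC1=O | intermediate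
15 | (2S)-5,7-dihydroxy-6-{2-hydroxy-5-[2-hydroxy-3-(2-hydroxybenzyl)benzyl]benzyl}-8-(2-hydroxybenzyl)-2-phenylchroman-4-one | O=C1C[C@@H](c2ccccc2)Oc2c(Cc3ccccc3O)c(O)c(Cc3cc(Cc4cccc(Cc5ccccc5O)c4O)ccc3O)c(O)c21 | target

**Summary**

Total step count: 6. Longest linear sequence: 4 steps (1 → 4 → 5 → 12 → 15, or 6 and 7 → 9 → 10 → 12 → 15).

**Steps most likely to fail**

Step 5 is the most exposed. The C6 preference over C8 is argued from chelation and from the general behaviour of 5,7-dihydroxyflavanones, not proven for this pair. The valuable saligenin 10 can also self-condense or add twice, and the ee of 5 must survive the Lewis acid. The fallback sets out from 5 and reverses the order of the two benzylations, so that the unselective event uses the cheap partner. Compound 5 with 0.9 equiv of 13 and ZnCl2 in dioxane gives (2S)-chamanetin F1 together with its 6-isomer, (2S)-isochamanetin F2; both are known natural products and are separated on silica. F1, whose C6 is the only free carbon of ring A, is then coupled with 10 under the same conditions. This gives 15 directly, so the route is rejoined at 15 and 12 is bypassed.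

Step 3 is the second risk. The boron template has to work on a bisphenol that can bridge boron, stop after one ring, and tolerate the salicylate unit of 7; the ionic hydrogenation must also beat Friedel–Crafts capture of the cation. The fallback sets out from 6 and replaces the template by a stepwise Friedel–Crafts approach. Ortho-formylation with MgCl2, Et3N and (CH2O)n gives 2-hydroxy-3-(2-hydroxybenzyl)benzaldehyde F3. NaBH4 reduces it to 2-(hydroxymethyl)-6-(2-hydroxybenzyl)phenol F4. F4 is added slowly to a large excess of neat commercial methyl salicylate (COC(=O)c1ccccc1O) with catalytic CH3SO3H at 60 °C, where the benzylic cation takes the position para to the salicylate OH. This gives 9, where the route is rejoined.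

Step 2 is the third risk. It depends on access to active enzyme and on outrunning the spontaneous racemic closure of 4 on a preparative scale with a poorly soluble substrate. The fallback sets out from 4 and replaces asymmetric catalysis by resolution with recycling. NaOAc in refluxing EtOH closes 4 to racemic pinocembrin F5. Preparative HPLC on cellulose tris(3,5-dimethylphenylcarbamate) gives 5, where the route is rejoined. The unwanted (2R)-pinocembrin F6 is re-opened to 4 with aqueous KOH and cyclised again.

**Further compounds**

F1 | step 5 | (2S)-chamanetin, (2S)-5,7-dihydroxy-8-(2-hydroxybenzyl)-2-phenylchroman-4-one | O=C1C[C@@H](c2ccccc2)Oc2c(Cc3ccccc3O)c(O)cc(O)c21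
F2 | step 5 | (2S)-isochamanetin, (2S)-5,7-dihydroxy-6-(2-hydroxybenzyl)-2-phenylchroman-4-one | O=C1C[C@@H](c2ccccc2)Oc2cc(O)c(Cc3ccccc3O)c(O)c21
F3 | step 3 | 2-hydroxy-3-(2-hydroxybenzyl)benzaldehyde | O=Cc1cccc(Cc2ccccc2O)c1O
F4 | step 3 | 2-(hydroxymethyl)-6-(2-hydroxybenzyl)phenol | OCc1cccc(Cc2ccccc2O)c1O
F5 | step 2 | racemic pinocembrin, 5,7-dihydroxy-2-phenylchroman-4-one | O=C1CC(c2ccccc2)Oc2cc(O)cc(O)c21
F6 | step 2 | (2R)-pinocembrin | O=C1C[C@H](c2ccccc2)Oc2cc(O)cc(O)c21
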